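42.4% of the charged substrate stood as side product A at the end of amber, and that reading is what you need for blue, the flask you take over. The last reading of blue, at 20.0 min, shows 41.2% side product A and 19.7% target.

| flask | substrate | reagent | remark | time |
|---|---|---|---|---|
| blue | 0.80 M | 0.88 M | the very flask that is asked about, followed so far |  |
| amber | 1.2 M | 0.88 M | run made earlier |  |
| flask | 0.80 M | 0.880 M |  | 2.5 h |

- blue (time / min: side product A / %, target / %): 1.33: 3.7, 2.3; 2.50: 9.6, 3.8; 5.00: 17.5, 8.1; 10.0: 30.4, 13.1; 20.0: 41.2, 19.7
- amber (time / h: side product A / %, target / %): 0.200: 33.0, 12.0; 0.417: 41.1, 17.6; 0.667: 41.3, 20.4; 1.33: 42.9, 21.2; 2.50: 42.4, 21.9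

(scatter of a reading: 0.5 percentage points)

- the analysis behind the earlier runs scatters by 0.5 percentage points, standard deviation

- ratio of side product A to target at 30 s
- ratio of side product A to target at 8.0 min
- ratio of side product A to target at 2.5 h

My own reckoning takes one reagent per side product A, which is an assumption, and borrows amber's final share for blue:

demand = 42.4% × 0.80 M = 0.339 M

reagent left = 1 − demand / 0.88 M = 61.5%

This is the reagent demand, the final share of side product A times [substrate] as charged. Add no reagent to blue: its demand lies below the [reagent] charged, so by this reckoning reagent stays in excess, and you should find about 61.5% of it at 2.5 h.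

The forecast for blue gives 2.3, 2.25 and 1.9, and it says of amber “A stops first while target creeps on”.

Blue gives 1.56, 2.39 and 1.71, so the forecast at 30 s stands 1.47 times too high, and the other two lie within tolerance.

    substrate ⇌ intermediate C (K = 1.00, k = 0.00110 s⁻¹)
    intermediate A → target (k = 0.0180 s⁻¹)
    substrate → intermediate A (k = 9.20 × 10⁻⁴ s⁻¹)
    substrate + intermediate A → side product B (k = 0.0380 L mol⁻¹ s⁻¹)
    reagent + intermediate C → side product A (k = 0.0200 L mol⁻¹ s⁻¹)
    reagent + intermediate A ⇌ intermediate B (K = 12.0 L mol⁻¹, k = 0.00670 L mol⁻¹ s⁻¹)
    substrate → decomposition product (k = 2.90 × 10⁻⁶ s⁻¹)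

Blue ended with 44.9% side product A and 59.1% of its reagent left, against the reckoned 61.5%. For the neighbour flask charged with 0.22 M reagent, its substrate as in blue, the same reckoning gives the same demand of 0.339 M, which is more than its charge. At one reagent each, its charge covers 27.5% of the substrate as side product A. That neighbour ended with 27.2% side product A, 0.94% of its reagent left and 37.4% target, a ratio of 0.728.

The runs stem from a simulated flask with made-up constants.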